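Put your sampling into the first minutes of this flask, while partner and target stand side by side.

    starting material + second chain carrier → released group + first chain carrier (k1 = 8.28 × 10⁵ /M/s)
    partner + first chain carrier → target + second chain carrier (k2 = 1.11 × 10⁵ /M/s)
    starting material + initiating radical → capped initiator + first chain carrier (k3 = 1.17 × 10⁶ /M/s)
    initiator → 2 initiating radical (k4 = 0.00240 /s)
    2 first chain carrier → ended chains B (k5 = 9.9 × 10⁷ /M/s)
    partner + target → over-reaction product (k6 = 0.346 /M/s)
    2 second chain carrier → ended chains A (k7 = 7 × 10⁸ /M/s)

starting material 20 mM; partner 14.0 mM; initiator 3.0 mM; time 1.0 h

- in percentages every species weighs as the starting material in it: one ended chains B counts as two
- a step written with two of one species runs at k times the square of its concentration and takes two of it each time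
- run time (flask): 1.0 h

1. conversion of starting material at 1.0 h
2. amount of target at 1.0 h, in percent of the starting material charged
3. amount of over-reaction product at 1.0 h, in percent of the starting material charged
4. amount of target if the flask were left three thousand times as long, in percent of the starting material charged

1. Compare rates at one moment. The step that makes target and the over-reaction step both consume partner, so partner cancels from their ratio. What remains is the over-reaction constant times target, over the chain constant times first chain carrier. At a steady level of that carrier, the ratio starts at zero and climbs as target grows.

2. Assume first chain carrier ends by pairing as fast as initiator feeds it. Its level is then the square root of the initiation constant times initiator over the pairing constant, 2.70 × 10⁻⁴ mM. Partner then falls pseudo-first-order, with a half-life of 23.2 s. That is shorter than the half-life of initiator, 4.81 min, so you may hold the carrier level constant during the fall.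

3. First way: when half the partner has gone, target stands near half the partner charge, and the ratio is 8.09%. Second way: sum the over-reaction rate over the whole fall and divide by the partner charge, which gives 8.09%. Both ways use the same constants and the same carrier level, so their agreement tests the averaging, not that level. Call the number the lost share, the fraction of charged partner taken by over-reaction.

4. Each lost partner also takes one target, so target is the partner charge times one minus twice the lost share. For this flask I reckon 5.66% of over-reaction product and 58.7% of target. Counting two cappings per initiator, conversion comes to 94.3%. The run lasts far longer than the partner's half-life, so I expect the same target after the long wait.

5. The forecast says conversion 94.5%, target 59.5%, over-reaction product 5.3% and long-wait target 59.5%, noting that “the partner and target coexist at millimolar levels”. Its target stands 0.80 percentage points above mine.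

6. The flask gives conversion 94.9%, target 60.1%, over-reaction product 4.97% and long-wait target 60.1%, with partner at 0% after 1.00 h. Read from that product, the lost share is 7.10%, below my 8.09%. Put into the target rule, this reading gives 60.1%, beside the 60.1% found.

7. Now take the flask with 50 mM of starting material. The lost share contains no starting material, so 8.09% stands and gives 2.27% of over-reaction product and 23.5% of target. That flask computes to 1.97% and 24.1%.

The rate constants stand for no real mixture; the flask was simulated.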